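**Retrosynthetic overview**
1. The last operations are Si–O cleavage and a face-selective hydrogenation of a C8 exomethylene, which is made from a C8 ketone and sets the C8 methyl.
2. The key disconnection is C9–C11. The extended dienolate of a C13 bicyclic β,γ-enone is alkylated with a C6 iodo ester of 1,3-protected glycerol (14 heavy atoms each, silyl groups aside).
3. Ring A is made first by Robinson annulation of isobutyraldehyde and methyl vinyl ketone. C6–C9 and C20 come from ethyl vinyl ketone. Ring B is closed second, at C9–C10, by an intramolecular Pd enolate/vinyl bromide coupling.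
4. C5 and the C1=C10 alkene come from CBS reduction of an α-bromo enone followed by a Myers reductive transposition (chirality transfer from C1 to C5).
5. The side chain comes from acrylate RCM, CuH conjugate reduction (C13), TMSI lactone opening and esterification with 1,3-bis-TBS-glycerol.

Assumption: comments use halimane locants (C5 ring-fusion CH, C8 CHMe, C9 quaternary C, C10 olefinic ring-fusion C, C13 side-chain CHMe), and in step 12 the ligand antipode that gives (R)-23 is taken.

**Core (rings A and B)**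

Step 1
Reactants: 1 isobutyraldehyde (2-methylpropanal); 2 methyl vinyl ketone (but-3-en-2-one)
Product: 3 4,4-dimethylcyclohex-2-en-1-one
Conditions: cat. H2SO4, toluene, reflux, Dean–Stark
Reagents that add atoms: none
Why: In this acid-catalysed Robinson annulation the enol of 1 adds to 2 (Michael), and the keto aldehyde can close by aldol condensation in only one way because the α-carbon of 1 has become quaternary; no stereocentre is formed.

Step 2
Reactants: 4 ethyl vinyl ketone (pent-1-en-3-one)
Product: 6 2-(2-bromoethyl)-2-ethyl-1,3-dioxolane, via 1-bromopentan-3-one 5 (not isolated)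
Conditions: anhydrous HBr in HOCH2CH2OH, 0 to 23 °C
Reagents that add atoms: hydrogen bromide, Br; ethylene glycol, OCCO
Why: Conjugate hydrobromination followed by HBr-catalysed ketalisation masks the ketone, so the primary bromide can be turned into a Grignard reagent.

Step 3
Reactants: 3 4,4-dimethylcyclohex-2-en-1-one; 6 2-(2-bromoethyl)-2-ethyl-1,3-dioxolane
Product: 8 rac-{[3-[2-(2-ethyl-1,3-dioxolan-2-yl)ethyl]-4,4-dimethylcyclohex-1-en-1-yl]oxy}trimethylsilane, via Grignard reagent 7 (not isolated)
Conditions: 6, Mg, THF, 25 °C; then CuBr·SMe2 (10 mol %), TMSCl, 3, THF, −78 to −40 °C; Et3N, pentane work-up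
Reagents that add atoms: magnesium, [Mg] (stays only in 7); chlorotrimethylsilane, C[Si](C)(C)Cl
Why: The copper-catalysed, TMSCl-accelerated conjugate addition of a Grignard reagent overcomes the neopentyl hindrance at C5 and traps the enolate regiospecifically; the racemic centre it makes is erased in step 4.

Step 4
Reactants: 8 racemic silyl enol ether
Product: 9 3-[2-(2-ethyl-1,3-dioxolan-2-yl)ethyl]-4,4-dimethylcyclohex-2-en-1-one
Conditions: Pd(OAc)2 (1.0 equiv), MeCN, 23 °C
Reagents that add atoms: none
Why: In this Saegusa–Ito oxidation the palladium enolate formed at C10 has only the C5–H as β-hydrogen, so the β-substituted enone is the single product.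

Step 5
Reactants: 9 β-substituted enone
Product: 11 2-bromo-3-[2-(2-ethyl-1,3-dioxolan-2-yl)ethyl]-4,4-dimethylcyclohex-2-en-1-one, via dibromo ketone 10 (not isolated)
Conditions: Br2, CH2Cl2, −10 °C; then Et3N, 0 to 23 °C
Reagents that add atoms: bromine, BrBr
Why: In this bromination–dehydrobromination sequence Br2 adds across the enone and Et3N removes the acidic α-H with loss of the β-bromide, which places the halide on C10 while the ketal sees no free acid.

Step 6
Reactants: 11 α-bromo enone
Product: 12 (1R)-2-bromo-3-[2-(2-ethyl-1,3-dioxolan-2-yl)ethyl]-4,4-dimethylcyclohex-2-en-1-ol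
Conditions: (S)-2-methyl-CBS-oxazaborolidine (20 mol %), BH3·SMe2, THF, −20 °C; MeOH, aqueous work-up
Reagents that add atoms: none
Why: In this Corey–Bakshi–Shibata reduction the bromoalkenyl arm acts as the large group and the ring CH2 as the small group, so the (S)-catalyst delivers hydride to one carbonyl face and sets the (R)-carbinol at C1.

Step 7
Reactants: 12 (1R)-allylic alcohol
Product: 15 2-{2-[(1S)-2-bromo-6,6-dimethylcyclohex-2-en-1-yl]ethyl}-2-ethyl-1,3-dioxolane, via N-allyl sulfonylhydrazine 13 (not isolated), via allylic diazene 14 (not isolated)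
Conditions: PPh3, DEAD, 2-nitrobenzenesulfonohydrazide, N-methylmorpholine, −30 °C, then 23 °C
Reagents that add atoms: 2-nitrobenzenesulfonohydrazide, NNS(=O)(=O)c1ccccc1[N+](=O)[O-] (its atoms stay only in 13 and 14)
Why: In this Myers reductive transposition the Mitsunobu displacement inverts C1, loss of the sulfinic acid gives the allylic diazene, and its retro-ene loss of N2 hands H suprafacially to C5, so the carbinol configuration becomes the (S) centre at C5 and the alkene lands at C1=C10 with bromine on C10.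

Step 8
Reactants: 15 vinyl bromide ketal
Product: 16 1-[(1S)-2-bromo-6,6-dimethylcyclohex-2-en-1-yl]pentan-3-one
Conditions: 1 M aq. HCl, THF, 23 °C
Reagents that add atoms: water, O
Why: Acid-catalysed acetal hydrolysis frees the ethyl ketone, and neither the vinyl bromide nor the purely allylic C5 centre is affected.

Step 9
Reactants: 16 bromo ketone
Product: 18 (4aS)-1,5,5-trimethyl-3,4,4a,5,6,7-hexahydronaphthalen-2(1H)-one (C1 epimers), via lithium dienolate 17 (not isolated)
Conditions: Pd2(dba)3 (2.5 mol %), P(t-Bu)3·HBF4 (10 mol %), LiN(SiMe3)2 (2.3 equiv), toluene, 23 to 50 °C; then AcOH, THF, −78 °C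
Reagents that add atoms: lithium bis(trimethylsilyl)amide, [Li+].C[Si](C)(C)[N-][Si](C)(C)C (Li stays only in 17)
Why: In this intramolecular palladium-catalysed ketone α-alkenylation zerovalent palladium inserts into the C10–Br bond, only the enolate on the ethyl side (C9) can close a six-membered ring, the product is stored as its dienolate and protonated kinetically at the α-carbon, C5 is never α or γ to a carbonyl in a protic medium, and the new C9 centre is irrelevant because it is re-enolised in step 16.

**Side chain**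

Step 10
Reactants: 19 3-methylbut-3-en-1-ol; 20 acryloyl chloride
Product: 21 3-methylbut-3-en-1-yl prop-2-enoate
Conditions: Et3N, CH2Cl2, 0 °C
Reagents that add atoms: none
Why: This is a plain O-acylation of a primary alcohol by an acid chloride.

Step 11
Reactants: 21 diene ester
Product: 22 4-methyl-5,6-dihydro-2H-pyran-2-one
Conditions: second-generation Grubbs catalyst RuCl2(=CHPh)(PCy3)(H2IMes) (3 mol %), CH2Cl2, reflux
Reagents that add atoms: none
Why: The ring-closing metathesis of an acrylate and a 1,1-disubstituted alkene to a six-membered unsaturated lactone is driven by loss of ethene.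

Step 12
Reactants: 22 unsaturated lactone
Product: 23 (4R)-4-methyloxan-2-one
Conditions: Cu(OAc)2·H2O (3 mol %), DTBM-SEGPHOS (3 mol %), (EtO)2MeSiH, t-BuOH, toluene, 0 °C
Reagents that add atoms: none
Why: In this asymmetric copper hydride conjugate reduction the ligated CuH adds hydride to one face of the β-methyl enoate and so sets C13 as R under catalyst control.

Step 13
Reactants: 23 (R)-lactone
Product: 25 (3S)-5-iodo-3-methylpentanoic acid, via trimethylsilyl ester 24 (not isolated)
Conditions: TMSI, CH2Cl2, 23 °C; then H2O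
Reagents that add atoms: iodotrimethylsilane, C[Si](C)(C)I
Why: In this SN2 dealkylative lactone opening, silylation of the carbonyl oxygen lets iodide attack the O–CH2 carbon; the stereocentre is untouched and its descriptor changes only because iodine changes the CIP ranking.

Step 14
Reactants: 26 glycerol
Product: 27 1,3-bis[(tert-butyldimethylsilyl)oxy]propan-2-ol
Conditions: TBSCl (2.05 equiv), imidazole, CH2Cl2, 0 °C
Reagents that add atoms: tert-butyldimethylsilyl chloride, CC(C)(C)[Si](C)(C)Cl
Why: Silylation is sterically selective for the two primary hydroxyls and leaves the secondary one free.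

Step 15
Reactants: 25 iodo acid; 27 protected glycerol
Product: 29 1,3-bis[(tert-butyldimethylsilyl)oxy]propan-2-yl (3S)-5-iodo-3-methylpentanoate, via acid chloride 28 (not isolated)
Conditions: (COCl)2, cat. DMF, CH2Cl2, 0 to 23 °C, concentrate; then 27, pyridine, cat. DMAP, CH2Cl2, 0 °C
Reagents that add atoms: oxalyl chloride, O=C(Cl)C(=O)Cl (Cl stays only in 28)
Why: Esterification through the acid chloride never produces a free carboxylate, which could displace iodide and re-form the lactone.

**Union and endgame**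

Step 16
Reactants: 18 bicyclic β,γ-enone; 29 iodo ester
Product: 31 1,3-bis[(tert-butyldimethylsilyl)oxy]propan-2-yl (3R)-3-methyl-5-[(1S,4aS)-1,5,5-trimethyl-2-oxo-1,2,3,4,4a,5,6,7-octahydronaphthalen-1-yl]pentanoate, via potassium dienolate 30 (not isolated)
Conditions: KN(SiMe3)2 (1.0 equiv), THF, −78 to −40 °C; then 29, DMPU, −40 to 0 °C
Reagents that add atoms: potassium bis(trimethylsilyl)amide, [K+].C[Si](C)(C)[N-][Si](C)(C)C (K stays only in 30)
Why: In this SN2 α-alkylation of an extended dienolate the base irreversibly removes the doubly activated C9–H, carbon attack at the α-terminus keeps the alkene at C1=C10, and the iodide enters axially through a chair-like transition state on the face of the axial H5 (the other face needs a twist-boat and is screened by the axial C4 methyl), which sets the quaternary C9 with the chain cis to H5.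

Step 17
Reactants: 31 keto ester
Product: 32 1,3-bis[(tert-butyldimethylsilyl)oxy]propan-2-yl (3R)-3-methyl-5-[(1R,4aS)-1,5,5-trimethyl-2-methylidene-1,2,3,4,4a,5,6,7-octahydronaphthalen-1-yl]pentanoate
Conditions: Zn, CH2Br2, TiCl4, THF/CH2Cl2, 0 to 23 °C
Reagents that add atoms: dibromomethane, BrCBr
Why: The non-basic Takai–Lombardo methylenation reagent converts hindered enolisable ketones and leaves esters, silyl ethers and the non-epimerisable quaternary C9 alone.

Step 18
Reactants: 32 exomethylene compound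
Product: 33 1,3-bis[(tert-butyldimethylsilyl)oxy]propan-2-yl (3R)-3-methyl-5-[(1R,2R,4aS)-1,2,5,5-tetramethyl-1,2,3,4,4a,5,6,7-octahydronaphthalen-1-yl]pentanoate
Conditions: H2 (1 atm), PtO2, EtOAc, 23 °C, stopped after 1 equiv
Reagents that add atoms: none
Why: In this heterogeneous catalytic hydrogenation the 1,1-disubstituted alkene reacts while the trisubstituted C1=C10 alkene next to the quaternary C9 stays inert, and the axial C9 side chain blocks its own face, so H2 arrives from the opposite face and gives the equatorial (8R) methyl cis to the chain.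

Step 19
Reactants: 33 bis-silyl ether
Product: 34 1,3-dihydroxypropan-2-yl (3R)-3-methyl-5-[(1R,2R,4aS)-1,2,5,5-tetramethyl-1,2,3,4,4a,5,6,7-octahydronaphthalen-1-yl]pentanoate (target)
Conditions: HF·pyridine, pyridine, THF, 0 °C
Reagents that add atoms: none
Why: Fluoride-mediated desilylation in a buffered, weakly acidic medium at low temperature removes both primary TBS groups without 2-to-1 acyl migration or any change at the four stereocentres.

**Compound list**
1 | isobutyraldehyde | CC(C)C=O | starting material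
2 | methyl vinyl ketone | CC(=O)C=C | starting material
3 | 4,4-dimethylcyclohex-2-en-1-one | CC1(C)CCC(=O)C=C1 | intermediate
4 | ethyl vinyl ketone | CCC(=O)C=C | starting material
5 | 1-bromopentan-3-one | CCC(=O)CCBr | intermediate
6 | 2-(2-bromoethyl)-2-ethyl-1,3-dioxolane | CCC1(CCBr)OCCO1 | intermediate
7 | [2-(2-ethyl-1,3-dioxolan-2-yl)ethyl]magnesium bromide | CCC1(CC[Mg]Br)OCCO1 | intermediate
8 | rac-{[3-[2-(2-ethyl-1,3-dioxolan-2-yl)ethyl]-4,4-dimethylcyclohex-1-en-1-yl]oxy}trimethylsilane | CCC1(CCC2C=C(O[Si](C)(C)C)CCC2(C)C)OCCO1 | intermediate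
9 | 3-[2-(2-ethyl-1,3-dioxolan-2-yl)ethyl]-4,4-dimethylcyclohex-2-en-1-one | CCC1(CCC2=CC(=O)CCC2(C)C)OCCO1 | intermediate
10 | 2,3-dibromo-3-[2-(2-ethyl-1,3-dioxolan-2-yl)ethyl]-4,4-dimethylcyclohexan-1-one | CCC1(CCC2(Br)C(Br)C(=O)CCC2(C)C)OCCO1 | intermediate
11 | 2-bromo-3-[2-(2-ethyl-1,3-dioxolan-2-yl)ethyl]-4,4-dimethylcyclohex-2-en-1-one | CCC1(CCC2=C(Br)C(=O)CCC2(C)C)OCCO1 | intermediate
12 | (1R)-2-bromo-3-[2-(2-ethyl-1,3-dioxolan-2-yl)ethyl]-4,4-dimethylcyclohex-2-en-1-ol | O[C@@H]1CCC(C)(C)C(CCC2(CC)OCCO2)=C1Br | intermediate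
13 | N-{(1S)-2-bromo-3-[2-(2-ethyl-1,3-dioxolan-2-yl)ethyl]-4,4-dimethylcyclohex-2-en-1-yl}-2-nitrobenzenesulfonohydrazide | NN([C@H]1CCC(C)(C)C(CCC2(CC)OCCO2)=C1Br)S(=O)(=O)c3ccccc3[N+](=O)[O-] | intermediate
14 | {(1S)-2-bromo-3-[2-(2-ethyl-1,3-dioxolan-2-yl)ethyl]-4,4-dimethylcyclohex-2-en-1-yl}diazene | N=N[C@H]1CCC(C)(C)C(CCC2(CC)OCCO2)=C1Br | intermediate
15 | 2-{2-[(1S)-2-bromo-6,6-dimethylcyclohex-2-en-1-yl]ethyl}-2-ethyl-1,3-dioxolane | BrC1=CCCC(C)(C)[C@@H]1CCC2(CC)OCCO2 | intermediate
16 | 1-[(1S)-2-bromo-6,6-dimethylcyclohex-2-en-1-yl]pentan-3-one | BrC1=CCCC(C)(C)[C@@H]1CCC(=O)CC | intermediate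
17 | lithium (4aS)-1,5,5-trimethyl-3,4,4a,5,6,7-hexahydronaphthalen-2-olate | [Li+].CC1=C([O-])CC[C@@H]2C1=CCCC2(C)C | intermediate
18 | (4aS)-1,5,5-trimethyl-3,4,4a,5,6,7-hexahydronaphthalen-2(1H)-one, C1 epimers | CC1C2=CCCC(C)(C)[C@@H]2CCC1=O | intermediate
19 | 3-methylbut-3-en-1-ol | CC(=C)CCO | starting material
20 | acryloyl chloride | C=CC(=O)Cl | starting material
21 | 3-methylbut-3-en-1-yl prop-2-enoate | C=CC(=O)OCCC(C)=C | intermediate
22 | 4-methyl-5,6-dihydro-2H-pyran-2-one | CC1=CC(=O)OCC1 | intermediate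
23 | (4R)-4-methyloxan-2-one | C[C@@H]1CCOC(=O)C1 | intermediate
24 | trimethylsilyl (3S)-5-iodo-3-methylpentanoate | C[C@H](CCI)CC(=O)O[Si](C)(C)C | intermediate
25 | (3S)-5-iodo-3-methylpentanoic acid | C[C@H](CCI)CC(=O)O | intermediate
26 | glycerol | OCC(O)CO | starting material
27 | 1,3-bis[(tert-butyldimethylsilyl)oxy]propan-2-ol | OC(CO[Si](C)(C)C(C)(C)C)CO[Si](C)(C)C(C)(C)C | intermediate
28 | (3S)-5-iodo-3-methylpentanoyl chloride | C[C@H](CCI)CC(=O)Cl | intermediate
29 | 1,3-bis[(tert-butyldimethylsilyl)oxy]propan-2-yl (3S)-5-iodo-3-methylpentanoate | C[C@H](CCI)CC(=O)OC(CO[Si](C)(C)C(C)(C)C)CO[Si](C)(C)C(C)(C)C | intermediate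
30 | potassium (4aS)-1,5,5-trimethyl-3,4,4a,5,6,7-hexahydronaphthalen-2-olate | [K+].CC1=C([O-])CC[C@@H]2C1=CCCC2(C)C | intermediate
31 | coupled keto ester, (3R,1S,4aS) | C[C@H](CC[C@@]1(C)C2=CCCC(C)(C)[C@@H]2CCC1=O)CC(=O)OC(CO[Si](C)(C)C(C)(C)C)CO[Si](C)(C)C(C)(C)C | intermediate
32 | exomethylene ester, (3R,1R,4aS) | C[C@H](CC[C@@]1(C)C2=CCCC(C)(C)[C@@H]2CCC1=C)CC(=O)OC(CO[Si](C)(C)C(C)(C)C)CO[Si](C)(C)C(C)(C)C | intermediate
33 | bis-TBS ether of the target, (3R,1R,2R,4aS) | C[C@H](CC[C@@]1(C)C2=CCCC(C)(C)[C@@H]2CC[C@H]1C)CC(=O)OC(CO[Si](C)(C)C(C)(C)C)CO[Si](C)(C)C(C)(C)C | intermediate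
34 | 1,3-dihydroxypropan-2-yl (3R)-3-methyl-5-[(1R,2R,4aS)-1,2,5,5-tetramethyl-1,2,3,4,4a,5,6,7-octahydronaphthalen-1-yl]pentanoate | C[C@H](CC[C@@]1(C)C2=CCCC(C)(C)[C@@H]2CC[C@H]1C)CC(=O)OC(CO)CO | target

**Counts**
Total step count: 19.
Longest linear sequence: 12 steps (step 1 or 2, then 3–9 and 16–19).

**Steps most likely to fail**

Step 9 (ring B closure). The vinyl bromide is flanked by a neopentyl-type centre, so slow oxidative addition or simple debromination may win. The fallback replaces the metal-mediated C–C closure with a classical aldol closure.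
- It sets out from 15. Miyaura borylation (B2pin2, PdCl2(dppf), KOAc, dioxane, 80 °C) gives the vinyl boronate F1.
- NaBO3·4H2O in THF/H2O oxidises it to the (S)-2-substituted 3,3-dimethylcyclohexanone F2, and 1 M HCl in THF frees the diketone F3.
- Pyrrolidine/AcOH closes F3 by a mild aldol condensation to the conjugated enone F4.
- TMSOTf/Et3N at 0 °C removes the less hindered γ-proton to give the heteroannular silyl dienol ether F5.
- MeLi in THF cleaves the O–Si bond and delivers lithium dienolate 17, where the route is rejoined. It can be quenched to 18 or alkylated directly with 29.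

Step 16 (fragment union). An unactivated primary iodide may react slowly with a tetrasubstituted dienolate, and O-alkylation, ester attack or modest facial selectivity are possible. The fallback makes the same bond with a carbonyl electrophile and removes the extra oxygen afterwards.
- It sets out from 29 and 30. Me3NO in DMSO (Ganem oxidation) converts 29 into the side-chain aldehyde F6.
- Dienolate 30 adds to F6 at −78 °C (aldol, same axial approach at C9) to give the β-hydroxy ketone F7.
- 1,1'-Thiocarbonyldiimidazole in warm toluene, under neutral conditions that avoid retro-aldol, gives the imidazolylthiocarbonate F8.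
- Bu3SnH/AIBN (Barton–McCombie deoxygenation) returns to the route at 31.

Step 17 (methylenation next to the quaternary C9). The ketone may only enolise or react sluggishly. The fallback brings in C17 by cross-coupling instead of carbonyl olefination.
- It sets out from 31. KN(SiMe3)2 and PhNTf2 at −78 °C give the enol triflate F9; the ketone C7–H is more acidic than the ester α-H.
- MeMgBr with Fe(acac)3 (5 mol %) in THF/NMP at −30 °C gives the C7=C8 trisubstituted alkene F10.
- Hydrogenation (H2, PtO2, EtOAc/AcOH), again from the face opposite the axial side chain, comes back to the route at 33.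

**Further compounds**
F1 | step 9 | 2-{2-[(1R)-6,6-dimethyl-2-(4,4,5,5-tetramethyl-1,3,2-dioxaborolan-2-yl)cyclohex-2-en-1-yl]ethyl}-2-ethyl-1,3-dioxolane | CC1(C)OB(OC1(C)C)C2=CCCC(C)(C)[C@@H]2CCC3(CC)OCCO3
F2 | step 9 | (2S)-2-[2-(2-ethyl-1,3-dioxolan-2-yl)ethyl]-3,3-dimethylcyclohexan-1-one | O=C1CCCC(C)(C)[C@@H]1CCC2(CC)OCCO2
F3 | step 9 | (2S)-3,3-dimethyl-2-(3-oxopentyl)cyclohexan-1-one | O=C1CCCC(C)(C)[C@@H]1CCC(=O)CC
F4 | step 9 | (4aS)-1,5,5-trimethyl-4,4a,5,6,7,8-hexahydronaphthalen-2(3H)-one | CC1=C2CCCC(C)(C)[C@@H]2CCC1=O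
F5 | step 9 | {[(4aS)-1,5,5-trimethyl-3,4,4a,5,6,7-hexahydronaphthalen-2-yl]oxy}trimethylsilane | CC1=C(O[Si](C)(C)C)CC[C@@H]2C1=CCCC2(C)C
F6 | step 16 | 1,3-bis[(tert-butyldimethylsilyl)oxy]propan-2-yl (3R)-3-methyl-5-oxopentanoate | C[C@H](CC=O)CC(=O)OC(CO[Si](C)(C)C(C)(C)C)CO[Si](C)(C)C(C)(C)C
F7 | step 16 | C11-hydroxy derivative of 31 (carbinol epimers, other centres as in 31) | C[C@H](CC(O)[C@@]1(C)C2=CCCC(C)(C)[C@@H]2CCC1=O)CC(=O)OC(CO[Si](C)(C)C(C)(C)C)CO[Si](C)(C)C(C)(C)C
F8 | step 16 | C11 O-(imidazol-1-ylthiocarbonyl) derivative of F7 | C[C@H](CC(OC(=S)n1ccnc1)[C@@]1(C)C2=CCCC(C)(C)[C@@H]2CCC1=O)CC(=O)OC(CO[Si](C)(C)C(C)(C)C)CO[Si](C)(C)C(C)(C)C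
F9 | step 17 | C8 enol triflate of 31 (C7=C8) | C[C@H](CC[C@@]1(C)C2=CCCC(C)(C)[C@@H]2CC=C1OS(=O)(=O)C(F)(F)F)CC(=O)OC(CO[Si](C)(C)C(C)(C)C)CO[Si](C)(C)C(C)(C)C
F10 | step 17 | C7=C8 alkene bearing the C8 methyl (7,8-didehydro-33) | C[C@H](CC[C@@]1(C)C2=CCCC(C)(C)[C@@H]2CC=C1C)CC(=O)OC(CO[Si](C)(C)C(C)(C)C)CO[Si](C)(C)C(C)(C)C
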